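## Structural features

The target 14 is a 3,4-dihydroisocoumarin. Aromatic ring A (C4a, C5, C6, C7, C8, C8a) is fused along C4a–C8a to the six-membered lactone ring B (C1, O2, C3, C4, C4a, C8a). Ring A carries a methoxy group at C6 and a free phenol at C8 that is hydrogen-bonded to the C1 carbonyl. C3 carries a linear 6-oxoundecyl chain: five methylenes, a ketone and an n-pentyl end. C3 (R) is the only stereocentre, so no neighbouring centre can relay its configuration, and it sits between two methylene groups (C4 and chain carbon C1') of similar size. The fragile elements are the lactone (hydride, strong nucleophiles, base), the enolisable ketone (organometallics) and the electron-rich ring with its acid-labile, easily oxidised benzylic positions in reduced intermediates. The real difficulty is to set C3 in absolute terms without a steric bias, and then to tell the two phenolic oxygens apart. The key step uses the fact that C3 bears O2 and lies between C4 and C1'. With C1'=C2' as a vinyl group, C3 is the internal end of an allyl unit, and O2 can come from a hydroxymethyl group on C8a (the future C1), so ring B closes by O2–C3 bond formation from an achiral butenyl benzyl alcohol.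

## Logic of the disconnections

**14 to 13.** The O–CH3 bond at C8 is re-formed. With both phenolic oxygens as methyl ethers the aromatic ring needs no differentiated protection and maps onto a commercial orsellinate. The demand is that the forward step cleaves only the C8 ether. The C1 carbonyl, peri to the C8 oxygen, allows a chelated Lewis acid to do this, while the C6 ether has no such neighbour.

**13 to 12.** The C1=O bond is removed, leaving a C1 methylene in a cyclic benzyl ether. Ring B can then be closed by a hydroxyl oxygen, and the lactone is kept away from the hydride, organometallic and hydrogenation steps. The demand is an oxidation that attacks C1 and not C4, C3–H, the ring or the ketone. C1 is the only carbon that is benzylic, α to oxygen, and ortho and para to the two methoxy groups.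

**12 to 11, then to 6 and 10.** The chain bond C1'–C2' is cut after a C1'=C2' double bond is introduced. This separates the small bicyclic core carrying the stereocentre from the achiral eleven-carbon keto chain and makes the route convergent. The demands are a cross-metathesis of a branched allylic ether that outruns homodimerisation, and a saturation that neither cleaves the allylic C3–O2 or benzylic C1–O2 bond nor moves the double bond onto C3.

**6 to 5.** The O2–C3 bond is cut. It is the one bond to the stereocentre that can be formed enantioselectively from an achiral substrate without prior functionalisation of C3, because the C3–H bond of 5 is allylic. Ring B and the stereocentre disappear together, leaving a tetrasubstituted benzene with two simple side chains. The demand is an enantioselective, branched-selective intramolecular allylic C–H etherification that tolerates an acid-labile, electron-rich benzylic alcohol. The design of 5 was checked and kept: the two methyl ethers make the later C1 oxidation selective, allow the chelation-controlled unmasking at C8, and do not bind palladium.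

**5 to 4, then to 1 and 2.** The hydroxymethyl carbon is traced to an ester carbon, and the C4–C3 bond is cut between the benzylic carbon and the allyl unit. The benzylic methyl group of 1 is acidified by the ortho ester, and 2 supplies three carbons including the terminal alkene. Both are commercial. The demands are that the benzylic anion forms without attacking the ester of a second molecule and is alkylated once, and that the reduction leaves the alkene alone.

**10 to 7 and 8.** The acyl–alkyl bond C5–C6 of the ketone is cut, giving a five-carbon alkenyl nucleophile and a six-carbon acyl electrophile, both commercial. The demand is that the acylation stops at the ketone.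

## Other disconnections considered

**Alternative 1:** Biomimetic aromatisation of a diketo-dioxinone. The cut is C4a–C8a of ring A, so the arene is built from a linear polycarbonyl chain. On heating, the dioxinone A1 loses acetone to give an acylketene, which methanol traps. The resulting triketo ester closes by aldol condensation and dehydration to the resorcylate A2.
- In favour: the conditions are mild and metal-free, and the oxygenation pattern of ring A is inherent. The C3 carbinol is installed in the open chain by well-established asymmetric chemistry, and on this point of stereochemical certainty the alternative is the better plan. It also needs no benzylic oxidation, which is a second point in its favour; ring B closes by simple desilylation and lactonisation.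
- Against: A1 needs a multistep assembly, and the remote ketone must travel as a ketal to keep it out of the aldol manifold. The β-silyloxy ketone in A1 may eliminate under the basic aromatisation. A2 still needs a selective methylation of the non-chelated para phenol.
- Comparison: the phenol differentiation is about equal to the chelation-controlled demethylation of the chosen plan. The chosen plan is clearly shorter and creates the stereocentre catalytically while it closes ring B.

**Alternative 2:** Hydroxyl-directed C–H carbonylation. The cuts are C1–C8a and C1–O2. The secondary alcohol of A3 directs Pd(OAc)2 (divalent palladium) to the ortho C–H bond, CO inserts, and the alkoxide closes onto the acyl palladium to give the lactone A4, which is identical with 13.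
- In favour: C1 arrives at the lactone oxidation level, so no chromium oxidation is needed, and on this point the alternative is the better plan. The symmetric 3,5-dimethoxyphenyl ring of A3 removes any regiochemical question, which makes it equal to the chosen plan there.
- Against: the key step does not create the stereocentre. It must already be in A3, typically from a resolved epoxide and an aryl metal over about four steps. A secondary carbinol is prone to β-hydride elimination to the ketone under divalent palladium with an oxidant. The C–H bond to be palladated is flanked by a methoxy group, and a stoichiometric silver oxidant and CO are needed.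
- Comparison: the step count is about equal to that of the chosen plan. The mechanism is less secure for a secondary, weakly coordinating alcohol.

**Alternative 3:** Diels–Alder benzannulation. The cuts are C8–C8a and C4a–C5. The electron-rich diene A6 adds across the triple bond of the chiral ynoate A5 on heating, and loss of methanol aromatises the adduct to A7.
- In favour: ring A is formed with the C8 phenol free and the C6 oxygen already methylated, so no selective demethylation is needed. On this point the alternative is the better plan. The regiochemistry follows from the polarisation of both partners, and the lactone again closes by desilylation.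
- Against: a β-alkyl ynoate is a sluggish dienophile, and the thermally sensitive ketene acetal A6 may decompose before it adds. A5 must be built with the stereocentre, a silyl ether and a ketal in place, over about five steps.
- Comparison: the route would be longer than the chosen one, and its key step builds the arene and not the stereocentre. The chosen plan buys the arene and spends its key step on the only real stereochemical problem.

Key step: step 3

Assumption: the enantiomer of the aryl sulfoxide–oxazoline ligand is chosen, from the known sense of induction of this ligand class, so that oxygen adds to the allyl face giving 3S in 6; the antipodal ligand would serve if the sense were opposite.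

## Route

Step 1
Reactants: 1 methyl 2,4-dimethoxy-6-methylbenzoate; 2 allyl bromide (3-bromoprop-1-ene)
Product: 4 methyl 2-(but-3-en-1-yl)-4,6-dimethoxybenzoate, via lithiated toluate 3 (not isolated)
Conditions: LiN(i-Pr)2 (LDA, commercial solution, 1.1 equiv), THF, −78 °C; then allyl bromide (1.3 equiv), −78 → 0 °C
Reagents that add atoms: lithium diisopropylamide, [Li+].CC(C)[N-]C(C)C (supplies the lithium of 3 only)
Why: Lateral (benzylic) lithiation: the ortho ester acidifies the methyl group and stabilises anion 3, which forms at −78 °C faster than it adds to a second ester. The soft benzylic carbanion is then alkylated once by the reactive allylic bromide (SN2), which installs the terminal alkene.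

Step 2
Reactants: 4 methyl 2-(but-3-en-1-yl)-4,6-dimethoxybenzoate
Product: 5 [2-(but-3-en-1-yl)-4,6-dimethoxyphenyl]methanol
Conditions: LiAlH4 (1.5 equiv), THF, 0 °C → rt; basic work-up (H2O, aq. NaOH)
Reagents that add atoms: none
Why: Hydride reduction of the hindered aryl ester to the primary benzylic alcohol; the isolated alkene and the aryl ethers are inert. The basic work-up and base-washed silica spare the acid-labile, electron-rich benzylic alcohol.

Step 3
Reactants: 5 [2-(but-3-en-1-yl)-4,6-dimethoxyphenyl]methanol
Product: 6 (3S)-3-ethenyl-6,8-dimethoxy-3,4-dihydro-1H-isochromene
Conditions: Pd(OAc)2 (10 mol%), enantiopure aryl sulfoxide–oxazoline ligand (10 mol%), Ph2P(O)OH (10 mol%), 2,6-dimethyl-1,4-benzoquinone (1.5 equiv), toluene, 45 °C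
Reagents that add atoms: none
Why: The ligand-bound Pd(OAc)2 (divalent palladium) coordinates the terminal alkene and removes a hydrogen from the allylic CH2 (the future C3) with carboxylate as internal base, giving a π-allyl palladium over C3 and the two vinyl carbons. The benzylic hydroxyl then attacks the internal allyl terminus, and the zerovalent palladium released is reoxidised by 2,6-dimethylbenzoquinone. The closest known reaction type is the enantioselective palladium/aryl sulfoxide–oxazoline allylic C–H oxidation of terminal olefins bearing a benzylic alcohol to 3-vinyl isochromans, so this is an application of that reaction to a dimethoxy-substituted ring. Ring B closes in a 6-exo mode (O2 onto C3, the rest of the allyl unit exocyclic); attack at the terminal carbon would need an eight-membered ring and is not expected. The C3 stereocentre is set by the chiral ligand alone, which differentiates the two faces of the π-allyl unit in the C–O bond-forming event, since the substrate is achiral. The step needs enantioselectivity, branched regioselectivity, and chemoselectivity for C–H cleavage over Wacker-type oxypalladation and over oxidation of the primary alcohol. The tether length secures the regiochemistry, the sulfoxide ligand class favours C–H cleavage, and the mild quinone should not oxidise a benzylic alcohol. The two ortho substituents also hold the hydroxymethyl group close to the butenyl chain, which should help the closure.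

Step 4
Reactants: 7 5-bromopent-1-ene; 8 hexanoyl chloride
Product: 10 undec-1-en-6-one, via pent-4-enylmagnesium bromide 9 (not isolated)
Conditions: Mg, THF, rt → 40 °C; then added to 8, Fe(acac)3 (3 mol%), THF, −78 °C
Reagents that add atoms: magnesium, [Mg] (supplies the magnesium of 9 only)
Why: Grignard formation followed by iron-catalysed acylation of the acid chloride, a cross-coupling-type ketone synthesis that is much faster at −78 °C than addition of the Grignard reagent to the ketone formed. The reaction should therefore stop at the ketone, and the terminal alkene is untouched.

Step 5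
Reactants: 6 (3S)-3-ethenyl-6,8-dimethoxy-3,4-dihydro-1H-isochromene; 10 undec-1-en-6-one
Product: 11 (1E)-1-[(3S)-6,8-dimethoxy-3,4-dihydro-1H-isochromen-3-yl]undec-1-en-6-one
Conditions: second-generation Hoveyda–Grubbs catalyst RuCl2(H2IMes)(=CH-C6H4-2-O-i-Pr) (5 mol%), 10 (3 equiv), 1,4-benzoquinone (10 mol%), CH2Cl2, 40 °C
Reagents that add atoms: none
Why: Olefin cross-metathesis: the unhindered alkene of 10, used in excess, loads the ruthenium carbene and couples with the slower α-branched allylic ether 6 with loss of ethene. The homodimer of 10 remains a competent partner, the quinone additive suppresses double-bond migration towards C3, and the E/Z ratio is irrelevant because the alkene is reduced next.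

Step 6
Reactants: 11 (1E)-1-[(3S)-6,8-dimethoxy-3,4-dihydro-1H-isochromen-3-yl]undec-1-en-6-one
Product: 12 1-[(3R)-6,8-dimethoxy-3,4-dihydro-1H-isochromen-3-yl]undecan-6-one
Conditions: H2 (3 atm), RhCl(PPh3)3 (5 mol%), toluene/EtOH 1:1, rt
Reagents that add atoms: none
Why: Homogeneous hydrogenation with RhCl(PPh3)3 saturates the disubstituted alkene without hydrogenolysis of the allylic C3–O2 or benzylic C1–O2 bond and without ketone reduction. It causes little alkene migration, so C3 keeps its spatial arrangement; the descriptor becomes R only through the change in priorities.

Step 7
Reactants: 12 1-[(3R)-6,8-dimethoxy-3,4-dihydro-1H-isochromen-3-yl]undecan-6-one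
Product: 13 (3R)-6,8-dimethoxy-3-(6-oxoundecyl)-3,4-dihydro-1H-isochromen-1-one
Conditions: pyridinium chlorochromate (C5H5NH)[CrO3Cl] (4 equiv), Celite, CH2Cl2, reflux
Reagents that add atoms: pyridinium chlorochromate, [O-][Cr](=O)(=O)Cl.c1cc[nH+]cc1
Why: Benzylic ether oxidation by hexavalent chromium converts the C1 methylene of the cyclic benzyl ether into the lactone carbonyl. C1 is the only carbon that is benzylic, α to oxygen and activated by the ortho (C8) and para (C6) methoxy groups, so C4, the C3–H bond and the dialkyl ketone should be left alone.

Step 8
Reactants: 13 (3R)-6,8-dimethoxy-3-(6-oxoundecyl)-3,4-dihydro-1H-isochromen-1-one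
Product: 14 (3R)-8-hydroxy-6-methoxy-3-(6-oxoundecyl)-3,4-dihydro-1H-isochromen-1-one
Conditions: BCl3 (1 M in CH2Cl2, 2.5 equiv), CH2Cl2, −78 → 0 °C; then H2O
Reagents that add atoms: none
Why: Chelation-controlled Lewis acid dealkylation: BCl3 binds the lactone carbonyl and the peri C8 methoxy oxygen in a six-membered chelate, and chloride removes that methyl group only. The C6 ether, the ketone and the lactone should survive at low temperature.

## Compound list

1 | methyl 2,4-dimethoxy-6-methylbenzoate | COC(=O)c1c(C)cc(OC)cc1OC | starting material
2 | allyl bromide (3-bromoprop-1-ene) | C=CCBr | starting material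
3 | methyl 2-(lithiomethyl)-4,6-dimethoxybenzoate | [Li]Cc1cc(OC)cc(OC)c1C(=O)OC | intermediate
4 | methyl 2-(but-3-en-1-yl)-4,6-dimethoxybenzoate | C=CCCc1cc(OC)cc(OC)c1C(=O)OC | intermediate
5 | [2-(but-3-en-1-yl)-4,6-dimethoxyphenyl]methanol | C=CCCc1cc(OC)cc(OC)c1CO | intermediate
6 | (3S)-3-ethenyl-6,8-dimethoxy-3,4-dihydro-1H-isochromene | C=C[C@@H]1Cc2cc(OC)cc(OC)c2CO1 | intermediate
7 | 5-bromopent-1-ene | C=CCCCBr | starting material
8 | hexanoyl chloride | CCCCCC(Cl)=O | starting material
9 | pent-4-en-1-ylmagnesium bromide | C=CCCC[Mg]Br | intermediate
10 | undec-1-en-6-one | C=CCCCC(=O)CCCCC | intermediate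
11 | (1E)-1-[(3S)-6,8-dimethoxy-3,4-dihydro-1H-isochromen-3-yl]undec-1-en-6-one | CCCCCC(=O)CCC/C=C/[C@@H]1Cc2cc(OC)cc(OC)c2CO1 | intermediate
12 | 1-[(3R)-6,8-dimethoxy-3,4-dihydro-1H-isochromen-3-yl]undecan-6-one | CCCCCC(=O)CCCCC[C@@H]1Cc2cc(OC)cc(OC)c2CO1 | intermediate
13 | (3R)-6,8-dimethoxy-3-(6-oxoundecyl)-3,4-dihydro-1H-isochromen-1-one | CCCCCC(=O)CCCCC[C@@H]1Cc2cc(OC)cc(OC)c2C(=O)O1 | intermediate
14 | (3R)-8-hydroxy-6-methoxy-3-(6-oxoundecyl)-3,4-dihydro-1H-isochromen-1-one | CCCCCC(=O)CCCCC[C@@H]1Cc2cc(OC)cc(O)c2C(=O)O1 | target

## Step count and least certain steps

Total step count: 8. Longest linear sequence: 7 steps (steps 1, 2, 3, 5, 6, 7, 8, from 1); step 4 is the one-step side branch to 10.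

**Step 3 (key step).** Three processes are the most likely to go wrong.
- Acid-promoted ionisation of the doubly methoxy-activated benzylic alcohol, leading to self-condensation.
- Palladium-mediated oxidation of the alcohol to the aldehyde.
- Insufficient facial discrimination by the ligand, because this electron-rich ring is more demanding than a plain benzyl alcohol.

The fallback changes both the bond that closes ring B and the source of chirality. It sets out from 2 and comes back at 6.
- Commercial 3,5-dimethoxyphenylmagnesium bromide is allylated with 2 (CuI cat., THF, 0 °C) to 3,5-dimethoxy-1-(prop-2-en-1-yl)benzene F1.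
- Epoxidation with mCPBA (CH2Cl2, NaHCO3) gives racemic 2-[(3,5-dimethoxyphenyl)methyl]oxirane F2.
- Jacobsen hydrolytic kinetic resolution, with the (salen)Co(OAc) enantiomer that hydrolyses the R epoxide, leaves (2S)-2-[(3,5-dimethoxyphenyl)methyl]oxirane F3.
- Excess dimethylsulfonium methylide (Me3SI, n-BuLi, THF, −10 °C → rt) converts the epoxide into the one-carbon-homologated allylic alcohol (2S)-1-(3,5-dimethoxyphenyl)but-3-en-2-ol F4.
- An oxa-Pictet–Spengler cyclisation with dimethoxymethane and BF3·OEt2 (CH2Cl2, 0 °C) closes ring B at C1–C8a, ortho to the side chain on the symmetric ring, and gives 6.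

**Step 5.** The likely failure is slow turnover of the α-branched allylic ether, so that homodimerisation of 10 and alkene migration (with erosion at C3) dominate. The fallback sets out from 6 and comes back at 12, which also makes step 6 unnecessary.
- Hydroboration of 6 with 9-BBN (THF) gives 9-{2-[(3R)-6,8-dimethoxy-3,4-dihydro-1H-isochromen-3-yl]ethyl}-9-borabicyclo[3.3.1]nonane F5, which is not isolated.
- F5 is coupled in an alkyl–alkyl Suzuki–Miyaura reaction (Pd(OAc)2, PCy3, K3PO4·H2O, THF, rt) with 1-bromononan-4-one F6.
- F6 is made from 4-bromobutanoyl chloride and pentylmagnesium bromide under the Fe(acac)3 conditions of step 4.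

**Step 7.** The likely failure is over-oxidation of the electron-rich ring, or sluggish conversion that forces conditions under which C4 is also attacked. The fallback separates hydride abstraction from the final oxidation. It sets out from 12 and comes back at 13.
- DDQ (1.2 equiv, CH2Cl2/H2O, 0 °C → rt) abstracts hydride from C1 only, and water traps the stabilised oxocarbenium ion to give the lactol 1-[(3R)-1-hydroxy-6,8-dimethoxy-3,4-dihydro-1H-isochromen-3-yl]undecan-6-one F7.
- Mild lactol oxidation (TEMPO cat., PhI(OAc)2, CH2Cl2, rt) then gives 13.

**Step 8.** The likely failure is loss of regioselectivity, with partial cleavage of the C6 ether as well, or Lewis acid-induced side reactions at the ketone on warming. The fallback reverses the logic. It sets out from 13 and comes back at 14.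
- Exhaustive demethylation with BBr3 (CH2Cl2, −78 → 0 °C) gives (3R)-6,8-dihydroxy-3-(6-oxoundecyl)-3,4-dihydro-1H-isochromen-1-one F8.
- Selective methylation of the non-chelated, more acidic C6 phenol (MeI 1.05 equiv, K2CO3, acetone, rt) gives 14; the hydrogen-bonded C8 phenol should stay free.

## Further compounds

F1 | step 3 | 3,5-dimethoxy-1-(prop-2-en-1-yl)benzene | C=CCc1cc(OC)cc(OC)c1
F2 | step 3 | rac-2-[(3,5-dimethoxyphenyl)methyl]oxirane | COc1cc(CC2CO2)cc(OC)c1
F3 | step 3 | (2S)-2-[(3,5-dimethoxyphenyl)methyl]oxirane | COc1cc(C[C@H]2CO2)cc(OC)c1
F4 | step 3 | (2S)-1-(3,5-dimethoxyphenyl)but-3-en-2-ol | C=C[C@@H](O)Cc1cc(OC)cc(OC)c1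
F5 | step 5 | 9-{2-[(3R)-6,8-dimethoxy-3,4-dihydro-1H-isochromen-3-yl]ethyl}-9-borabicyclo[3.3.1]nonane | B1(CC[C@@H]2Cc3cc(OC)cc(OC)c3CO2)C4CCCC1CCC4
F6 | step 5 | 1-bromononan-4-one | BrCCCC(=O)CCCCC
F7 | step 7 | 1-[(3R)-1-hydroxy-6,8-dimethoxy-3,4-dihydro-1H-isochromen-3-yl]undecan-6-one | CCCCCC(=O)CCCCC[C@@H]1Cc2cc(OC)cc(OC)c2C(O)O1
F8 | step 8 | (3R)-6,8-dihydroxy-3-(6-oxoundecyl)-3,4-dihydro-1H-isochromen-1-one | CCCCCC(=O)CCCCC[C@@H]1Cc2cc(O)cc(O)c2C(=O)O1
A1 | alternative 1 | 6-[(6R)-6-[(tert-butyldimethylsilyl)oxy]-2,4-dioxo-11-(2-pentyl-1,3-dioxolan-2-yl)undecyl]-2,2-dimethyl-4H-1,3-dioxin-4-one | CC1(C)OC(=CC(=O)O1)CC(=O)CC(=O)C[C@H](O[Si](C)(C)C(C)(C)C)CCCCCC2(OCCO2)CCCCC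
A2 | alternative 1 | methyl 2-[(2R)-2-[(tert-butyldimethylsilyl)oxy]-7-(2-pentyl-1,3-dioxolan-2-yl)heptyl]-4,6-dihydroxybenzoate | CCCCCC1(OCCO1)CCCCC[C@@H](O[Si](C)(C)C(C)(C)C)Cc2cc(O)cc(O)c2C(=O)OC
A3 | alternative 2 | (12R)-13-(3,5-dimethoxyphenyl)-12-hydroxytridecan-6-one | CCCCCC(=O)CCCCC[C@@H](O)Cc1cc(OC)cc(OC)c1
A4 | alternative 2 | (3R)-6,8-dimethoxy-3-(6-oxoundecyl)-3,4-dihydro-1H-isochromen-1-one | CCCCCC(=O)CCCCC[C@@H]1Cc2cc(OC)cc(OC)c2C(=O)O1
A5 | alternative 3 | methyl (5R)-5-[(tert-butyldimethylsilyl)oxy]-10-(2-pentyl-1,3-dioxolan-2-yl)dec-2-ynoate | COC(=O)C#CC[C@H](O[Si](C)(C)C(C)(C)C)CCCCCC1(OCCO1)CCCCC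
A6 | alternative 3 | 1,3-dimethoxy-1-[(trimethylsilyl)oxy]buta-1,3-diene | C=C(OC)C=C(OC)O[Si](C)(C)C
A7 | alternative 3 | methyl 2-[(2R)-2-[(tert-butyldimethylsilyl)oxy]-7-(2-pentyl-1,3-dioxolan-2-yl)heptyl]-6-hydroxy-4-methoxybenzoate | CCCCCC1(OCCO1)CCCCC[C@@H](O[Si](C)(C)C(C)(C)C)Cc2cc(OC)cc(O)c2C(=O)OC
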